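The lactone ring (O1, carbonyl C2, C3, C4, C5, C6) is treated as an oxa-[4+2] adduct at the acetal oxidation level. O1 and C6 come from the formyl group of an alpha-branched E-enal that already carries the side chain C7–C13 with its C14 acetate, both trisubstituted alkenes and a silyl-protected C13 alcohol; C2–C5 come from a 1-methoxy-2-homoprenylbutadiene. One chromium-catalysed enantioselective hetero-Diels–Alder reaction forms C5–C6 and O1–C2, closes the ring and sets C6 (R). The enal is built from nerol through a Morita–Baylis–Hillman sequence; acetal hydrolysis, lactol oxidation and desilylation finish the synthesis.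

Key step: step 12

Assumption: the facial sense of the chromium catalyst is taken from its behaviour with 1-methoxybutadiene and simple aldehydes, where the ligand from (1R,2S)-1-amino-2-indanol leads to the (2S,6R) cis-acetal; the antipodal ligand is equally available should enal 11 react with the opposite sense.

Step 1
Reactants: 1 nerol
Product: 2 tert-butyl{[(2Z)-3,7-dimethylocta-2,6-dien-1-yl]oxy}diphenylsilane
Conditions: TBDPSCl, imidazole, DMF, 0 °C to rt
Reagents that add atoms: tert-butyl(chloro)diphenylsilane, CC(C)(C)[Si](Cl)(c1ccccc1)c1ccccc1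
Why: Silylation of the primary allylic alcohol with a silyl chloride and imidazole is a standard protection, and the bulky silyl ether should survive all later steps until fluoride is applied.

Step 2
Reactants: 2 tert-butyl{[(2Z)-3,7-dimethylocta-2,6-dien-1-yl]oxy}diphenylsilane
Product: 3 tert-butyl{[(2Z)-5-(3,3-dimethyloxiran-2-yl)-3-methylpent-2-en-1-yl]oxy}diphenylsilane (racemic at the oxirane)
Conditions: mCPBA (1.05 equiv), CH2Cl2, −20 to 0 °C
Reagents that add atoms: 3-chloroperoxybenzoic acid, OOC(=O)c1cccc(Cl)c1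
Why: Prilezhaev epoxidation should occur at the more electron-rich distal alkene, because the other alkene is deactivated by its allylic silyloxy group; the new oxirane stereocentre is racemic and is destroyed in step 3.

Step 3
Reactants: 3 tert-butyl{[(2Z)-5-(3,3-dimethyloxiran-2-yl)-3-methylpent-2-en-1-yl]oxy}diphenylsilane
Product: 5 (4Z)-6-[(tert-butyldiphenylsilyl)oxy]-4-methylhex-4-enal, via vicinal diol 4 (not isolated)
Conditions: H5IO6 (1.2 equiv), THF/Et2O, 0 °C
Reagents that add atoms: none
Why: Periodic acid should open the epoxide with water at the tertiary carbon and cleave the resulting diol at once (Malaprade glycol cleavage), so the aldehyde keeps the epoxide oxygen while the Z alkene and the silyl ether are untouched.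

Step 4
Reactants: 5 (4Z)-6-[(tert-butyldiphenylsilyl)oxy]-4-methylhex-4-enal; 6 methyl acrylate
Product: 7 methyl (6Z)-8-[(tert-butyldiphenylsilyl)oxy]-3-hydroxy-6-methyl-2-methylideneoct-6-enoate (racemic)
Conditions: methyl acrylate (3 equiv), DABCO (1 equiv), 1,4-dioxane/H2O 1:1, rt
Reagents that add atoms: none
Why: Morita–Baylis–Hillman reaction, in which the amine adds to the acrylate and the resulting enolate attacks the unhindered aliphatic aldehyde; the carbinol centre is racemic and is removed in step 5.

Step 5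
Reactants: 7 methyl (6Z)-8-[(tert-butyldiphenylsilyl)oxy]-3-hydroxy-6-methyl-2-methylideneoct-6-enoate
Product: 8 methyl (2Z,6Z)-2-(bromomethyl)-8-[(tert-butyldiphenylsilyl)oxy]-6-methylocta-2,6-dienoate
Conditions: NBS, Me2S, CH2Cl2, 0 °C to rt
Reagents that add atoms: N-bromosuccinimide, O=C1CCC(=O)N1Br
Why: The bromosulfonium reagent activates the hydroxyl and bromide attacks the methylene terminus in an SN2′ allylic transposition, which for Morita–Baylis–Hillman alcohols of aliphatic aldehydes is known to give the trisubstituted alkene with the ester trans to the chain.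

Step 6
Reactants: 8 methyl (2Z,6Z)-2-(bromomethyl)-8-[(tert-butyldiphenylsilyl)oxy]-6-methylocta-2,6-dienoate
Product: 9 (2Z,6Z)-2-(bromomethyl)-8-[(tert-butyldiphenylsilyl)oxy]-6-methylocta-2,6-dien-1-ol
Conditions: i-Bu2AlH (2.2 equiv), CH2Cl2, −78 °C
Reagents that add atoms: none
Why: Hydride 1,2-reduction of the conjugated ester by i-Bu2AlH at low temperature should give the allylic alcohol without touching the allylic bromide or the alkene geometry.

Step 7
Reactants: 9 (2Z,6Z)-2-(bromomethyl)-8-[(tert-butyldiphenylsilyl)oxy]-6-methylocta-2,6-dien-1-ol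
Product: 10 (2Z,6Z)-2-(bromomethyl)-8-[(tert-butyldiphenylsilyl)oxy]-6-methylocta-2,6-dienal
Conditions: activated MnO2 (excess), CH2Cl2, rt
Reagents that add atoms: none
Why: MnO2 oxidation of an allylic alcohol to the enal runs under neutral heterogeneous conditions that should leave the bromide, the silyl ether and both alkene geometries intact.

Step 8
Reactants: 10 (2Z,6Z)-2-(bromomethyl)-8-[(tert-butyldiphenylsilyl)oxy]-6-methylocta-2,6-dienal
Product: 11 (2E,6Z)-2-(acetoxymethyl)-8-[(tert-butyldiphenylsilyl)oxy]-6-methylocta-2,6-dienal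
Conditions: KOAc, DMF, 0 °C to rt
Reagents that add atoms: potassium acetate, CC(=O)[O-].[K+]
Why: Nucleophilic allylic substitution of the activated bromide by acetate; any SN2′ adduct can return by a second allylic substitution to the conjugated enal, whose E geometry (formyl trans to the chain) is the thermodynamic one.

Step 9
Reactants: 12 5-bromo-2-methylpent-2-ene; 13 methyl dimethoxyacetate
Product: 15 1,1-dimethoxy-6-methylhept-5-en-2-one, via 4-methylpent-3-enylmagnesium bromide 14 (not isolated)
Conditions: Mg, THF, rt; then added to 13, THF, −78 °C; NH4Cl quench at −78 °C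
Reagents that add atoms: none
Why: Grignard acylation of an alpha,alpha-dialkoxy ester should stop at the ketone, because the magnesium-chelated tetrahedral intermediate persists at −78 °C until the quench.

Step 10
Reactants: 15 1,1-dimethoxy-6-methylhept-5-en-2-one
Product: 16 (2Z)-3-(dimethoxymethyl)-7-methylocta-2,6-diene
Conditions: EtPPh3Br, KN(SiMe3)2, THF, 0 °C; then 15, −78 °C to rt
Reagents that add atoms: ethyltriphenylphosphonium bromide, CC[P+](c1ccccc1)(c1ccccc1)c1ccccc1.[Br-]
Why: Wittig olefination of an alpha-keto acetal with a non-stabilised ylide is expected to place the new methyl group mainly cis to the oxygenated carbon (Z), and either alkene isomer carries the gamma-methyl group needed in step 11.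

Step 11
Reactants: 16 (2Z)-3-(dimethoxymethyl)-7-methylocta-2,6-diene
Product: 17 (1E)-1-methoxy-2-(4-methylpent-3-enyl)buta-1,3-diene
Conditions: n-BuLi, t-BuOK (1.5 equiv each), THF, −95 °C; then H2O
Reagents that add atoms: none
Why: Superbase-induced 1,4-elimination of methanol from an alpha,beta-unsaturated acetal (gamma-deprotonation of the methyl group, loss of methoxide) should, from the conformer with the acetal C–H eclipsing the alkene, place the methoxy group cis to the homoprenyl chain, which is the 1E isomer.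

Step 12
Reactants: 11 (2E,6Z)-2-(acetoxymethyl)-8-[(tert-butyldiphenylsilyl)oxy]-6-methylocta-2,6-dienal; 17 (1E)-1-methoxy-2-(4-methylpent-3-enyl)buta-1,3-diene
Product: 18 (2S,6R)-6-[(2E,6Z)-1-acetoxy-8-[(tert-butyldiphenylsilyl)oxy]-6-methylocta-2,6-dien-2-yl]-2-methoxy-3-(4-methylpent-3-enyl)-5,6-dihydro-2H-pyran
Conditions: CrCl(L) (5 mol %; L = dianion C27H29NO2 of the Schiff base of (1R,2S)-1-amino-2-indanol and 3-(1-adamantyl)-2-hydroxy-5-methylbenzaldehyde; trivalent chromium), powdered 4 Å molecular sieves, 17 (3 equiv), minimal t-BuOMe, rt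
Reagents that add atoms: none
Why: The aldehyde oxygen of 11 binds to the trivalent chromium centre and the s-cis diene adds in a concerted, asynchronous [4+2], the C5–C6 bond (diene CH2 terminus to carbonyl carbon) leading and the O1–C2 bond following. The closest known reaction type is the chromium Schiff-base-catalysed hetero-Diels–Alder reaction of 1-methoxybutadiene with aldehydes. The six-membered dihydropyran closes by intermolecular cycloaddition, both ring bonds forming in the one step. C6 is set by the catalyst, which shields one face of the bound formyl group (6R expected with the (1R,2S) ligand), and C2 follows from the endo approach of the 1E diene to give the cis acetal, a centre that is removed in step 14. The step needs attack at C=O and not carbo-Diels–Alder addition at C7=C8 or use of the enal as a heterodiene; the beta-substituted, trisubstituted C7=C8 alkene is a poor partner in both roles, while the electron-withdrawing acetoxymethyl group raises the electrophilicity of the formyl group. The acetate and the silyl ether should be spectators under this mild Lewis acid.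

Step 13
Reactants: 18 (2S,6R)-6-[(2E,6Z)-1-acetoxy-8-[(tert-butyldiphenylsilyl)oxy]-6-methylocta-2,6-dien-2-yl]-2-methoxy-3-(4-methylpent-3-enyl)-5,6-dihydro-2H-pyran
Product: 19 (6R)-6-[(2E,6Z)-1-acetoxy-8-[(tert-butyldiphenylsilyl)oxy]-6-methylocta-2,6-dien-2-yl]-3-(4-methylpent-3-enyl)-5,6-dihydro-2H-pyran-2-ol (anomer mixture)
Conditions: PPTS (cat.), acetone/H2O 10:1, rt
Reagents that add atoms: water, O
Why: Acid-catalysed acetal hydrolysis through the allylic oxocarbenium ion, which water traps at once; the weak acid should spare the silyl ether and the acetate, and C6 is not involved.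

Step 14
Reactants: 19 (6R)-6-[(2E,6Z)-1-acetoxy-8-[(tert-butyldiphenylsilyl)oxy]-6-methylocta-2,6-dien-2-yl]-3-(4-methylpent-3-enyl)-5,6-dihydro-2H-pyran-2-ol
Product: 20 (6R)-6-[(2E,6Z)-1-acetoxy-8-[(tert-butyldiphenylsilyl)oxy]-6-methylocta-2,6-dien-2-yl]-3-(4-methylpent-3-enyl)-5,6-dihydro-2H-pyran-2-one
Conditions: activated MnO2 (excess), CH2Cl2, rt
Reagents that add atoms: none
Why: Lactol oxidation by MnO2, which accepts the allylic hemiacetal as it does an allylic alcohol, should give the alpha,beta-unsaturated delta-lactone; no other free hydroxyl is present and C6 is untouched.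

Step 15
Reactants: 20 (6R)-6-[(2E,6Z)-1-acetoxy-8-[(tert-butyldiphenylsilyl)oxy]-6-methylocta-2,6-dien-2-yl]-3-(4-methylpent-3-enyl)-5,6-dihydro-2H-pyran-2-one
Product: 21 (6R)-6-[(2E,6Z)-1-acetoxy-8-hydroxy-6-methylocta-2,6-dien-2-yl]-3-(4-methylpent-3-enyl)-5,6-dihydro-2H-pyran-2-one
Conditions: HF·pyridine, pyridine, THF, 0 °C to rt
Reagents that add atoms: none
Why: Fluoride-mediated desilylation driven by Si–F bond formation; the buffered, non-basic medium should leave the acetate, the lactone and the alkenes unchanged and avoid acyl migration.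

Compound list

1 | nerol, (2Z)-3,7-dimethylocta-2,6-dien-1-ol | CC(C)=CCC/C(C)=C\CO | starting material
2 | tert-butyl{[(2Z)-3,7-dimethylocta-2,6-dien-1-yl]oxy}diphenylsilane | CC(C)=CCC/C(C)=C\CO[Si](c1ccccc1)(c1ccccc1)C(C)(C)C | intermediate
3 | tert-butyl{[(2Z)-5-(3,3-dimethyloxiran-2-yl)-3-methylpent-2-en-1-yl]oxy}diphenylsilane (racemic) | CC1(C)OC1CC/C(C)=C\CO[Si](c1ccccc1)(c1ccccc1)C(C)(C)C | intermediate
4 | (6Z)-8-[(tert-butyldiphenylsilyl)oxy]-2,6-dimethyloct-6-ene-2,3-diol (racemic, not isolated) | CC(C)(O)C(O)CC/C(C)=C\CO[Si](c1ccccc1)(c1ccccc1)C(C)(C)C | intermediate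
5 | (4Z)-6-[(tert-butyldiphenylsilyl)oxy]-4-methylhex-4-enal | O=CCC/C(C)=C\CO[Si](c1ccccc1)(c1ccccc1)C(C)(C)C | intermediate
6 | methyl acrylate | C=CC(=O)OC | starting material
7 | methyl (6Z)-8-[(tert-butyldiphenylsilyl)oxy]-3-hydroxy-6-methyl-2-methylideneoct-6-enoate (racemic) | C=C(C(=O)OC)C(O)CC/C(C)=C\CO[Si](c1ccccc1)(c1ccccc1)C(C)(C)C | intermediate
8 | methyl (2Z,6Z)-2-(bromomethyl)-8-[(tert-butyldiphenylsilyl)oxy]-6-methylocta-2,6-dienoate | COC(=O)/C(CBr)=C/CC/C(C)=C\CO[Si](c1ccccc1)(c1ccccc1)C(C)(C)C | intermediate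
9 | (2Z,6Z)-2-(bromomethyl)-8-[(tert-butyldiphenylsilyl)oxy]-6-methylocta-2,6-dien-1-ol | OC/C(CBr)=C/CC/C(C)=C\CO[Si](c1ccccc1)(c1ccccc1)C(C)(C)C | intermediate
10 | (2Z,6Z)-2-(bromomethyl)-8-[(tert-butyldiphenylsilyl)oxy]-6-methylocta-2,6-dienal | O=C/C(CBr)=C/CC/C(C)=C\CO[Si](c1ccccc1)(c1ccccc1)C(C)(C)C | intermediate
11 | (2E,6Z)-2-(acetoxymethyl)-8-[(tert-butyldiphenylsilyl)oxy]-6-methylocta-2,6-dienal | CC(=O)OC/C(=C\CC/C(C)=C\CO[Si](c1ccccc1)(c1ccccc1)C(C)(C)C)C=O | intermediate
12 | 5-bromo-2-methylpent-2-ene | CC(C)=CCCBr | starting material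
13 | methyl dimethoxyacetate | COC(OC)C(=O)OC | starting material
14 | 4-methylpent-3-enylmagnesium bromide (not isolated) | CC(C)=CCC[Mg]Br | intermediate
15 | 1,1-dimethoxy-6-methylhept-5-en-2-one | COC(OC)C(=O)CCC=C(C)C | intermediate
16 | (2Z)-3-(dimethoxymethyl)-7-methylocta-2,6-diene | C/C=C(/CCC=C(C)C)C(OC)OC | intermediate
17 | (1E)-1-methoxy-2-(4-methylpent-3-enyl)buta-1,3-diene | CO/C=C(/C=C)CCC=C(C)C | intermediate
18 | (2S,6R)-6-[(2E,6Z)-1-acetoxy-8-[(tert-butyldiphenylsilyl)oxy]-6-methylocta-2,6-dien-2-yl]-2-methoxy-3-(4-methylpent-3-enyl)-5,6-dihydro-2H-pyran | CC(=O)OC/C(=C\CC/C(C)=C\CO[Si](c1ccccc1)(c1ccccc1)C(C)(C)C)[C@H]1CC=C(CCC=C(C)C)[C@@H](OC)O1 | intermediate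
19 | (6R)-6-[(2E,6Z)-1-acetoxy-8-[(tert-butyldiphenylsilyl)oxy]-6-methylocta-2,6-dien-2-yl]-3-(4-methylpent-3-enyl)-5,6-dihydro-2H-pyran-2-ol (anomer mixture) | CC(=O)OC/C(=C\CC/C(C)=C\CO[Si](c1ccccc1)(c1ccccc1)C(C)(C)C)[C@H]1CC=C(CCC=C(C)C)C(O)O1 | intermediate
20 | (6R)-6-[(2E,6Z)-1-acetoxy-8-[(tert-butyldiphenylsilyl)oxy]-6-methylocta-2,6-dien-2-yl]-3-(4-methylpent-3-enyl)-5,6-dihydro-2H-pyran-2-one | CC(=O)OC/C(=C\CC/C(C)=C\CO[Si](c1ccccc1)(c1ccccc1)C(C)(C)C)[C@H]1CC=C(CCC=C(C)C)C(=O)O1 | intermediate
21 | (6R)-6-[(2E,6Z)-1-acetoxy-8-hydroxy-6-methylocta-2,6-dien-2-yl]-3-(4-methylpent-3-enyl)-5,6-dihydro-2H-pyran-2-one | CC(=O)OC/C(=C\CC/C(C)=C\CO)[C@H]1CC=C(CCC=C(C)C)C(=O)O1 | target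

Total step count: 15 (steps 1–8 to the enal, steps 9–11 to the diene, step 12, steps 13–15).
Longest linear sequence: 12 steps (steps 1–8 and 12–15).

Steps most likely to fail

Step 12. What may go wrong: the alpha-branched enal may react too slowly, the diene may add to C7=C8 in place of the formyl group, or the facial selectivity at the aldehyde may be poor. Fallback: build the ring by allylation, acylation and ring-closing metathesis, all known chemistry. Setting out from enal 11, Brown allylboration with (+)-Ipc2B(allyl) (the reagent from (−)-alpha-pinene; Et2O, −78 °C; ethanolamine work-up to spare the acetate) should add allyl to the Re face of the formyl group and give [(2E,6Z)-8-[(tert-butyldiphenylsilyl)oxy]-2-[(1R)-1-hydroxybut-3-enyl]-6-methylocta-2,6-dienyl] acetate F1. The acyl partner comes from bromide 12: alkylation of triethyl phosphonoacetate (NaH, DMSO) to ethyl 2-(diethoxyphosphoryl)-6-methylhept-5-enoate F2, Horner–Wadsworth–Emmons methylenation with aqueous formaldehyde and K2CO3 to ethyl 6-methyl-2-methylidenehept-5-enoate F3, and LiOH hydrolysis to 6-methyl-2-methylidenehept-5-enoic acid F4. Steglich esterification of F1 with F4 (DCC, DMAP, CH2Cl2) should give (1R)-1-[(2E,6Z)-1-acetoxy-8-[(tert-butyldiphenylsilyl)oxy]-6-methylocta-2,6-dien-2-yl]but-3-enyl 6-methyl-2-methylidenehept-5-enoate F5. Ring-closing metathesis with the second-generation Grubbs catalyst (CH2Cl2, 40 °C) joins the terminal vinyl group and the acrylate methylene, the only alkene pair able to give an unstrained ring, and comes back to the route at lactone 20.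

Step 11. What may go wrong: loss of control over the enol ether geometry, or metalation at another allylic site by the superbase. Fallback: form the C1=C2 enol ether by a stereospecific Horner–Wittig olefination. Setting out from bromide 12 by way of Grignard reagent 14, acylation with N-methoxy-N-methylacrylamide (THF, −78 °C, acidic quench) should give 7-methylocta-1,6-dien-3-one F6. Addition of lithiated (methoxymethyl)diphenylphosphine oxide (LiN(i-Pr)2, THF, −78 °C) gives two separable beta-hydroxy phosphine oxides, of which rac-(1S,2R)-1-(diphenylphosphoryl)-1-methoxy-2-(4-methylpent-3-enyl)but-3-en-2-ol F7 is kept. Its syn-elimination with KH in THF comes back to the route at diene 17 as the 1E isomer only.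

Step 8. What may go wrong: allylic transposition or degradation of the very reactive bromomethyl enal under acetate, with erosion of the C7=C8 geometry. Fallback: exchange the order of substitution and oxidation. Setting out from bromo alcohol 9, KOAc in DMF displaces the unactivated allylic bromide to give [(2Z,6Z)-8-[(tert-butyldiphenylsilyl)oxy]-2-(hydroxymethyl)-6-methylocta-2,6-dienyl] acetate F8, and MnO2 in CH2Cl2 then oxidises the remaining allylic alcohol, coming back to the route at enal 11.

Further compounds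

F1 | step 12 | [(2E,6Z)-8-[(tert-butyldiphenylsilyl)oxy]-2-[(1R)-1-hydroxybut-3-enyl]-6-methylocta-2,6-dienyl] acetate | CC(=O)OC/C(=C\CC/C(C)=C\CO[Si](c1ccccc1)(c1ccccc1)C(C)(C)C)[C@H](O)CC=C
F2 | step 12 | ethyl 2-(diethoxyphosphoryl)-6-methylhept-5-enoate | CCOC(=O)C(CCC=C(C)C)P(=O)(OCC)OCC
F3 | step 12 | ethyl 6-methyl-2-methylidenehept-5-enoate | CCOC(=O)C(=C)CCC=C(C)C
F4 | step 12 | 6-methyl-2-methylidenehept-5-enoic acid | OC(=O)C(=C)CCC=C(C)C
F5 | step 12 | (1R)-1-[(2E,6Z)-1-acetoxy-8-[(tert-butyldiphenylsilyl)oxy]-6-methylocta-2,6-dien-2-yl]but-3-enyl 6-methyl-2-methylidenehept-5-enoate | CC(=O)OC/C(=C\CC/C(C)=C\CO[Si](c1ccccc1)(c1ccccc1)C(C)(C)C)[C@H](OC(=O)C(=C)CCC=C(C)C)CC=C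
F6 | step 11 | 7-methylocta-1,6-dien-3-one | C=CC(=O)CCC=C(C)C
F7 | step 11 | rac-(1S,2R)-1-(diphenylphosphoryl)-1-methoxy-2-(4-methylpent-3-enyl)but-3-en-2-ol | CO[C@@H](P(=O)(c1ccccc1)c1ccccc1)[C@](O)(C=C)CCC=C(C)C
F8 | step 8 | [(2Z,6Z)-8-[(tert-butyldiphenylsilyl)oxy]-2-(hydroxymethyl)-6-methylocta-2,6-dienyl] acetate | CC(=O)OC/C(=C\CC/C(C)=C\CO[Si](c1ccccc1)(c1ccccc1)C(C)(C)C)CO
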